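**Assumption:** the target has no stereocentres. The quaternary carbon of the 1,1-dimethylallyl group carries two identical methyls, so "single enantiomer" is moot. Both indoles and the central benzene are carried in pre-formed, so no rings are constructed in the route.

## Retrosynthesis
- Target ← removal of two indole N-Boc groups from a bis(indol-3-yl) phenol.
- That phenol ← two sequential Negishi couplings on one dibromophenol. The hindered 2-(1,1-dimethylallyl)indol-3-yl goes first, at the Br flanked by two OMe. The plain indol-3-yl goes second, at the Br ortho to the phenol.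
- The dibromophenol ← statistical mono-O-demethylation of the symmetric 1,4-dibromo-2,3,5,6-tetramethoxybenzene. Symmetry makes the position of the single OH unambiguous. That dibromide comes from commercial 1,2,4,5-tetramethoxybenzene.
- The 2-reverse-prenyl indole arm comes from indole by C2 reverse prenylation, then C3 iodination and N-Boc protection. The second indole arm is commercial N-Boc-3-iodoindole.

## Forward route

**Step 1**
Reactants: 1, 1,2,4,5-tetramethoxybenzene
Product: 2, 1,4-dibromo-2,3,5,6-tetramethoxybenzene
Conditions: NBS (2.1 equiv), MeCN, 0 °C → rt, dark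
Reagents that add atoms: NBS, O=C1CCC(=O)N1Br
Why: electrophilic aromatic bromination; the two free ring C–H positions are para to each other and strongly activated, so only the 1,4-dibromide forms.

**Step 2**
Reactants: 2
Product: 3, 2,5-dibromo-3,4,6-trimethoxyphenol
Conditions: BCl3 (1.0 equiv), CH2Cl2, −78 → 0 °C; aq. NaHCO3 quench; recover 2 and the bis-phenol
Reagents that add atoms: none
Why: Lewis-acid aryl methyl ether cleavage; all four OMe groups of 2 are equivalent, so statistical mono-demethylation gives a single constitutional isomer, which fixes the future OH position.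

**Step 3**
Reactants: 4, indole
Product: 5, 2-(2-methylbut-3-en-2-yl)-1H-indole
Conditions: (i) t-BuOCl, Et3N, THF, −78 °C; (ii) prenyl-9-BBN, −78 °C → rt; aqueous work-up
Reagents that add atoms: prenyl-9-BBN, CC(C)=CCB1C2CCCC1CCC2
Why: C2 reverse prenylation via the 3-chloroindolenine; the allylborane adds through its γ-carbon in a six-membered transition state, giving the C(CH3)2CH=CH2 group, and loss of HCl re-aromatises the indole. No stereocentre results.

**Step 4**
Reactants: 5
Product: 6, 3-iodo-2-(2-methylbut-3-en-2-yl)-1H-indole
Conditions: NIS (1.05 equiv), DMF, 0 °C, dark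
Reagents that add atoms: NIS, O=C1CCC(=O)N1I
Why: electrophilic iodination at the most nucleophilic indole position (C3); the terminal vinyl group is far less reactive.

**Step 5**
Reactants: 6
Product: 7, tert-butyl 3-iodo-2-(2-methylbut-3-en-2-yl)indole-1-carboxylate
Conditions: Boc2O (1.5 equiv), DMAP (0.2 equiv), MeCN, rt
Reagents that add atoms: Boc2O, CC(C)(C)OC(=O)OC(=O)OC(C)(C)C
Why: N-acylation removes the acidic N–H so the C3 iodide can be converted to an organometallic; the planar Boc group tolerates the adjacent tertiary alkyl.

**Step 6**
Reactants: 3, 2,5-dibromo-3,4,6-trimethoxyphenol; 7, tert-butyl 3-iodo-2-(2-methylbut-3-en-2-yl)indole-1-carboxylate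
Product: 8, tert-butyl 3-(4-bromo-5-hydroxy-2,3,6-trimethoxyphenyl)-2-(2-methylbut-3-en-2-yl)indole-1-carboxylate
Conditions: 7 + iPrMgCl·LiCl, THF, −20 °C, then ZnCl2 gives the 3-indolylzinc chloride. Add this (1.1 equiv) to the sodium phenoxide of 3 (NaH, THF), Pd-PEPPSI-IPent (5 mol %), THF, 60 °C
Reagents that add atoms: none
Why: Negishi coupling; the phenoxide deactivates the ortho C–Br towards oxidative addition, so coupling occurs at the Br between the two OMe groups, placing the hindered indole at the correct carbon. The bulky NHC-Pd catalyst is chosen for the tetra-ortho-substituted biaryl bond.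

**Step 7**
Reactants: 8; 9, tert-butyl 3-iodoindole-1-carboxylate
Product: 10, tert-butyl 3-[4-(1-Boc-indol-3-yl)-5-hydroxy-2,3,6-trimethoxyphenyl]-2-(2-methylbut-3-en-2-yl)indole-1-carboxylate
Conditions: 9 + iPrMgCl·LiCl, THF, −20 °C, then ZnCl2 gives the 3-indolylzinc chloride (2 equiv). Add to 8 (as its sodium phenoxide, NaH), Pd-PEPPSI-IPent (5–10 mol %), THF, 65 °C
Reagents that add atoms: none
Why: Negishi coupling at the only remaining C–Br; the less hindered unsubstituted indolyl nucleophile makes this bond, and the ortho free OH is tolerated.

**Step 8**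
Reactants: 10
Product: 11, asterriquinol I
Conditions: NaOMe (3 equiv), MeOH/THF, rt
Reagents that add atoms: none
Why: methanolysis of the activated indole N-Boc carbamates frees both N–H groups; the aryl OMe groups, the free phenol and the vinyl group are inert to these mild basic conditions.

## Compound list
1 | 1,2,4,5-tetramethoxybenzene | COc1cc(OC)c(OC)cc1OC | starting material
2 | 1,4-dibromo-2,3,5,6-tetramethoxybenzene | COc1c(Br)c(OC)c(OC)c(Br)c1OC | intermediate
3 | 2,5-dibromo-3,4,6-trimethoxyphenol | Oc1c(Br)c(OC)c(OC)c(Br)c1OC | intermediate
4 | indole | c1ccc2[nH]ccc2c1 | starting material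
5 | 2-(2-methylbut-3-en-2-yl)-1H-indole | C=CC(C)(C)c1cc2ccccc2[nH]1 | intermediate
6 | 3-iodo-2-(2-methylbut-3-en-2-yl)-1H-indole | C=CC(C)(C)c1[nH]c2ccccc2c1I | intermediate
7 | tert-butyl 3-iodo-2-(2-methylbut-3-en-2-yl)indole-1-carboxylate | C=CC(C)(C)c1c(I)c2ccccc2n1C(=O)OC(C)(C)C | intermediate
8 | tert-butyl 3-(4-bromo-5-hydroxy-2,3,6-trimethoxyphenyl)-2-(2-methylbut-3-en-2-yl)indole-1-carboxylate | C=CC(C)(C)c1n(C(=O)OC(C)(C)C)c2ccccc2c1-c1c(OC)c(OC)c(Br)c(O)c1OC | intermediate
9 | tert-butyl 3-iodoindole-1-carboxylate | CC(C)(C)OC(=O)n1cc(I)c2ccccc21 | starting material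
10 | bis-N-Boc coupled phenol (see Step 7) | C=CC(C)(C)c1n(C(=O)OC(C)(C)C)c2ccccc2c1-c1c(OC)c(OC)c(-c2cn(C(=O)OC(C)(C)C)c3ccccc23)c(O)c1OC | intermediate
11 | asterriquinol I (achiral) | C=CC(C)(C)c1[nH]c2ccccc2c1-c1c(OC)c(O)c(-c2c[nH]c3ccccc23)c(OC)c1OC | target

## Totals
Total steps: 8. Longest linear sequence: 6 (indole → 5 → 6 → 7 → 8 → 10 → 11). The ring-side sequence is 5 steps.

## Three steps most likely to fail
1. **Step 6.** It needs a tetra-ortho-substituted biaryl bond and Br-site selectivity governed only by the phenoxide.
   - Fallback: oxidise 3 (CAN) to 2,5-dibromo-3,6-dimethoxybenzoquinone. Add the indolyl-MgBr of 6 by addition–elimination, then the second indole. Reduce with Na2S2O4, mono-allylate the less hindered OH (next to the simple indole), methylate the other OH, and remove the allyl group with Pd(0). This is a non-Pd, quinone-based route.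
2. **Step 7.** Coupling at a Br that is ortho to the phenoxide and an OMe is hindered, and the phenoxide could transfer Boc.
   - Fallback: convert 8 (O-protected as the MOM ether) to its pinacol boronate and couple it with 9 under Suzuki conditions, reversing the polarity of the coupling partners. Remove the MOM group together with the Boc groups.
3. **Step 2.** Mono-demethylation is statistical, so yield is limited and over-demethylation is possible.
   - Fallback: make 3 from 2,5-dibromo-3,6-dimethoxybenzoquinone by Na2S2O4 reduction followed by one equivalent of Me2SO4/K2CO3. The symmetric substrate again gives one regioisomer.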